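**Retrosynthetic overview**

1. The 26-membered ring is opened at C15–C16 (Stille) and at the lactone bond C1–O25 (esterification). This gives a C16–C25 tetraenylstannane (from L-fucal) and a C1–C15 iodoalkene acid.
2. C2–C3 comes from an aldol of the pivalaldehyde acetal (1,3-dioxan-4-one) of (S)-3-hydroxyoctanoic acid, which sets C2 and C3 from C1'.
3. C4–C5 is made by a SmI2 Reformatsky closure of an O7 bromoacetate onto the C5 aldehyde. O7 stands five atoms from C3, so O7–C3–C4–C5–C6–C7 can be a six-membered lactone whose trans 4-hydroxy-6-alkyl pattern is the syn C5/C7 diol. C3 is carried at the acid level, and the O7–C3 bond (not in the target) is cut afterwards.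
4. C7–C11 comes from a three-component dithiane linchpin coupling of two epoxides: C5–C8 from (R)-epichlorohydrin, and C10–C15 with C11–C13 from L-arabinose.
5. Ring order: acetonide rings, then the temporary lactone (closed, then opened), and the macrocycle last.

Key step: step 16

Remark: atoms are numbered as in the macrolide (C1 lactone carbonyl, C25 the CH(CH3)–O carbon, C1' the side-chain carbinol); L-arabinose is drawn open-chain.

**Route**

Step 1
Reactants: 1 L-arabinose
Product: 2 L-arabinose diethyl dithioacetal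
Conditions: EtSH, conc. HCl, 0 °C
Reagents that add atoms: ethanethiol, CCS
Why: acid-catalysed dithioacetalisation traps the open-chain aldose, whose three carbinol carbons become C13, C12 and C11 unchanged.

Step 2
Reactants: 2 L-arabinose diethyl dithioacetal
Product: 3 2,3:4,5-di-O-isopropylidene dithioacetal
Conditions: Me2C(OMe)2, acetone, TsOH (cat.), rt
Reagents that add atoms: 2,2-dimethoxypropane, COC(C)(C)OC
Why: thermodynamic acetalisation should give the two dioxolanes on the threo 2,3-diol and the terminal 4,5-diol.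

Step 3
Reactants: 3 2,3:4,5-di-O-isopropylidene dithioacetal
Product: 4 2,3:4,5-di-O-isopropylidene-aldehydo-L-arabinose
Conditions: I2, NaHCO3, acetone/H2O, 0 °C
Reagents that add atoms: water, O
Why: iodine-promoted, buffered hydrolysis of the dithioacetal should free the aldehyde without loss of the acetonides or epimerisation.

Step 4
Reactants: 4 2,3:4,5-di-O-isopropylidene-aldehydo-L-arabinose
Product: 5 terminal alkyne
Conditions: MeC(O)C(N2)P(O)(OMe)2, K2CO3, MeOH, 0 °C → rt
Reagents that add atoms: dimethyl (1-diazo-2-oxopropyl)phosphonate, COP(=O)(OC)C(=[N+]=[N-])C(C)=O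
Why: Seyferth–Gilbert homologation with the Ohira–Bestmann reagent turns the aldehyde carbon into C14 of a terminal alkyne (new carbon C15) under base mild enough to keep the α-alkoxy centre.

Step 5
Reactants: 5 terminal alkyne
Product: 7 (E)-iodoalkene, via alkenylalane 6 (not isolated)
Conditions: Me3Al, Cp2ZrCl2 (cat.), H2O (1 equiv), CH2Cl2, −23 °C; then I2, THF, −23 → 0 °C
Reagents that add atoms: trimethylaluminium, C[Al](C)C; iodine, II
Why: zirconium-catalysed carboalumination (Negishi) adds methyl to C14 and aluminium to C15 in a syn fashion, and iodinolysis with retention gives the (E)-iodoalkene.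

Step 6
Reactants: 7 (E)-iodoalkene
Product: 8 terminal diol
Conditions: AcOH/H2O (7:3), rt
Reagents that add atoms: none
Why: the terminal monosubstituted dioxolane is hydrolysed faster than the internal trans-disubstituted one.

Step 7
Reactants: 8 terminal diol
Product: 10 C10–C15 epoxide, via primary tosylate 9 (not isolated)
Conditions: NaH, N-tosylimidazole, THF, 0 °C → rt
Reagents that add atoms: none
Why: selective sulfonylation of the primary alkoxide and intramolecular Williamson closure by the C11 alkoxide give the terminal epoxide with retention at C11.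

Step 8
Reactants: 11 (R)-epichlorohydrin
Product: 13 (R)-2-allyloxirane, via chlorohydrin 12 (not isolated)
Conditions: CH2=CHMgBr, CuI (cat.), THF, −40 °C; then NaOH, H2O/Et2O, rt
Reagents that add atoms: vinylmagnesium bromide, C=C[Mg]Br
Why: copper-catalysed Grignard opening at the epoxide CH2 and base-induced closure onto the CH2Cl carbon leave the stereocentre (future C7) untouched.

Step 9
Reactants: 14 2-(tert-butyldimethylsilyl)-1,3-dithiane; 13 (R)-2-allyloxirane; 10 C10–C15 epoxide
Product: 17 C5–C15 dithiane alcohol, via lithium alkoxide 15 (not isolated), via lithiated silyl ether 16 (not isolated)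
Conditions: t-BuLi (1.0 equiv), Et2O, −78 → −45 °C; 13, −78 → −25 °C; then 10, HMPA/THF, −78 °C → rt
Reagents that add atoms: none
Why: dithiane linchpin (anion relay) coupling: the lithiated dithiane opens 13 at its CH2, HMPA triggers the 1,4-Brook rearrangement that silylates O7 and regenerates a dithiane anion, and this anion opens 10 at C10, so both epoxide stereocentres are kept and only O11 stays free.

Step 10
Reactants: 17 C5–C15 dithiane alcohol
Product: 18 C9 ketone
Conditions: MeI, CaCO3, MeCN/H2O (9:1), 45 °C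
Reagents that add atoms: water, O
Why: S-methylation and hydrolysis should unmask the C9 ketone under conditions that spare the silyl ether, the acetonide and the iodoalkene.

Step 11
Reactants: 18 C9 ketone
Product: 19 anti-C9/C11 diol
Conditions: Me4NBH(OAc)3, MeCN/AcOH (1:1), −30 °C
Reagents that add atoms: none
Why: Evans–Saksena reduction: the free C11 hydroxyl binds boron and delivers hydride intramolecularly through a chair transition state, giving the 1,3-anti diol (C9 of the target), while the silylated O7 cannot direct.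

Step 12
Reactants: 19 anti-C9/C11 diol
Product: 20 C9/C11 acetonide
Conditions: Me2C(OMe)2, PPTS (cat.), CH2Cl2, rt
Reagents that add atoms: 2,2-dimethoxypropane, COC(C)(C)OC
Why: acid-catalysed ketal exchange should protect the anti-1,3-diol as its dioxane.

Step 13
Reactants: 20 C9/C11 acetonide
Product: 21 C7 alcohol
Conditions: Bu4NF, THF, 0 °C → rt
Reagents that add atoms: none
Why: fluoride removes the only silyl ether and frees O7 for the tether.

Step 14
Reactants: 21 C7 alcohol
Product: 22 C7 bromoacetate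
Conditions: BrCH2COBr, pyridine, CH2Cl2, −20 °C
Reagents that add atoms: bromoacetyl bromide, BrCC(Br)=O
Why: acylation of the secondary alcohol installs C3 and C4 as a temporary ester tether on O7.

Step 15
Reactants: 22 C7 bromoacetate
Product: 24 C5 aldehyde, via diol 23 (not isolated)
Conditions: OsO4 (cat.), NaIO4, 2,6-lutidine, dioxane/H2O (3:1), rt
Reagents that add atoms: sodium periodate, [Na+].[O-]I(=O)(=O)=O (source of the aldehyde oxygen through OsO4)
Why: Lemieux–Johnson cleavage: the monosubstituted alkene is dihydroxylated much faster than the trisubstituted iodoalkene, and buffered periodate cleavage gives the β-acyloxy aldehyde, which is used at once.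

Step 16
Reactants: 24 C5 aldehyde
Product: 26 trans-hydroxy lactone, via samarium enolate 25 (not isolated)
Conditions: SmI2 (2.2 equiv), THF, −78 °C
Reagents that add atoms: none
Why: SmI2 reduces the C–Br bond by two single-electron transfers to the trivalent-samarium ester enolate 25, whose C4 adds to the C5 aldehyde (intramolecular Reformatsky reaction). The closest known reaction type is the SmI2-promoted cyclisation of β-(bromoacetoxy) aldehydes to β-hydroxy-δ-valerolactones. The only ring closed is the six-membered lactone O7–C3–C4–C5–C6–C7, formed in the 6-(enolendo)-exo-trig mode. The new C5 centre is set by the C7 centre: samarium bridges the enolate oxygen and the aldehyde oxygen in a chair-like bicyclic transition state that holds the C5–O bond axial and the C8 chain on C7 equatorial, which gives the trans 4-hydroxy-6-alkyl lactone, that is the syn C5/C7 diol. The step needs 1,3-induction, secured by the O7–C3 ester tether, and chemoselective reduction of the α-bromo ester beside the iodoalkene and the aldehyde, secured by the much faster electron transfer to the activated C–Br bond at −78 °C without HMPA.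

Step 17
Reactants: 26 trans-hydroxy lactone
Product: 27 C5/C7 diol Weinreb amide
Conditions: MeNH(OMe)·HCl, Me3Al, CH2Cl2, 0 °C → rt
Reagents that add atoms: N,O-dimethylhydroxylamine hydrochloride, CNOC.Cl
Why: aluminium amide aminolysis opens the lactone at the acyl C3–O7 bond, which removes the temporary tether and frees the syn diol.

Step 18
Reactants: 27 C5/C7 diol Weinreb amide
Product: 28 C5/C7 acetonide Weinreb amide
Conditions: Me2C(OMe)2, PPTS (cat.), CH2Cl2, rt
Reagents that add atoms: 2,2-dimethoxypropane, COC(C)(C)OC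
Why: the syn-1,3-diol should close readily to the chair dioxane.

Step 19
Reactants: 28 C5/C7 acetonide Weinreb amide
Product: 29 C3 aldehyde
Conditions: iBu2AlH, THF, −78 °C; aq. Rochelle salt
Reagents that add atoms: none
Why: the chelated tetrahedral intermediate of the Weinreb amide stops the reduction at the aldehyde.

Step 20
Reactants: 30 methyl 3-oxooctanoate
Product: 31 methyl (S)-3-hydroxyoctanoate
Conditions: H2 (50 atm), RuCl2[(S)-BINAP] (cat.), MeOH, 50 °C
Reagents that add atoms: none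
Why: Noyori hydrogenation of the β-keto ester with the (S)-BINAP ruthenium catalyst should give the (S)-carbinol (C1').

Step 21
Reactants: 31 methyl (S)-3-hydroxyoctanoate
Product: 32 (S)-3-hydroxyoctanoic acid
Conditions: LiOH, THF/H2O, rt; then 1 M HCl
Reagents that add atoms: lithium hydroxide, [Li+].[OH-]
Why: simple saponification does not touch the carbinol centre.

Step 22
Reactants: 32 (S)-3-hydroxyoctanoic acid
Product: 33 (2S,6S)-2-tert-butyl-6-pentyl-1,3-dioxan-4-one
Conditions: t-BuCHO, TsOH (cat.), CH2Cl2, reflux, water removal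
Reagents that add atoms: pivalaldehyde, CC(C)(C)C=O
Why: acetalisation under thermodynamic control gives the cis dioxanone with both substituents equatorial, so that C1' fixes the acetal centre and the ring conformation.

Step 23
Reactants: 33 (2S,6S)-2-tert-butyl-6-pentyl-1,3-dioxan-4-one; 29 C3 aldehyde
Product: 35 aldol adduct, via lithium enolate 34 (not isolated)
Conditions: LiN(iPr)2, THF, −78 °C; then 29, −78 °C; AcOH quench
Reagents that add atoms: none
Why: lithium aldol of the ring-fixed (E)-enolate through a Zimmerman–Traxler chair: the aldehyde should enter trans to the C1' pentyl group (sets C2) and the (E)-geometry should give the 2,3-anti adduct (sets C3), which together is the all-syn C1'/C2/C3 triad of the target.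

Step 24
Reactants: 35 aldol adduct
Product: 36 C1',C3-dihydroxy acid
Conditions: LiOH, THF/H2O, 0 °C; then 1 M HCl to pH 4, 0 °C
Reagents that add atoms: lithium hydroxide, [Li+].[OH-]
Why: hydroxide attacks the acylal carbonyl and the hemiacetal collapses to pivalaldehyde, which frees the C1 acid and the C1' hydroxyl.

Step 25
Reactants: 36 C1',C3-dihydroxy acid
Product: 38 bis(triethylsilyl) acid, via silyl ester 37 (not isolated)
Conditions: Et3SiOTf (3.5 equiv), 2,6-lutidine, CH2Cl2, −78 → 0 °C; then K2CO3, MeOH/THF/H2O, 0 °C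
Reagents that add atoms: triethylsilyl trifluoromethanesulfonate, CC[Si](CC)(CC)OS(=O)(=O)C(F)(F)F
Why: exhaustive silylation followed by selective cleavage of the labile silyl ester should leave the two silyl ethers and the free acid.

Step 26
Reactants: 39 3,4-di-O-acetyl-L-fucal
Product: 40 L-fucal
Conditions: K2CO3 (cat.), MeOH, rt
Reagents that add atoms: none
Why: Zemplén-type transesterification removes both acetates without touching the enol ether.

Step 27
Reactants: 40 L-fucal
Product: 41 3-O-acetyl-L-fucal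
Conditions: AcCl (1.0 equiv), 2,4,6-collidine, CH2Cl2, −78 °C
Reagents that add atoms: acetyl chloride, CC(Cl)=O
Why: the equatorial allylic 3-hydroxyl should be acylated faster than the axial 4-hydroxyl.

Step 28
Reactants: 41 3-O-acetyl-L-fucal
Product: 42 3-O-acetyl-4-O-(tert-butyldimethylsilyl)-L-fucal
Conditions: t-BuMe2SiCl, imidazole, DMAP (cat.), DMF, 40 °C
Reagents that add atoms: tert-butyldimethylsilyl chloride, CC(C)(C)[Si](C)(C)Cl
Why: silylation without Lewis acid protects O4 (future O24) and avoids Ferrier ionisation of the allylic acetate.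

Step 29
Reactants: 42 3-O-acetyl-4-O-(tert-butyldimethylsilyl)-L-fucal
Product: 43 (2E,4S,5S)-4-silyloxy-5-hydroxyhex-2-enal
Conditions: HgSO4 (cat.), 5 mM H2SO4, 1,4-dioxane/H2O, rt
Reagents that add atoms: water, O
Why: Perlin hydrolysis: mercury-assisted hydration of the glycal, ring opening and loss of the C3 acetate give the (E)-enal, in which the former ring oxygen is the free C25 hydroxyl and O24 keeps its silyl group, with C24 and C25 taken unchanged from L-fucose.

Step 30
Reactants: 43 (2E,4S,5S)-4-silyloxy-5-hydroxyhex-2-enal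
Product: 44 (2E,4E)-dienal
Conditions: Ph3P=CHCHO, toluene, 60 °C
Reagents that add atoms: (triphenylphosphoranylidene)acetaldehyde, O=CC=P(c1ccccc1)(c1ccccc1)c1ccccc1
Why: Wittig reaction of the stabilised ylide should give the (E)-configured two-carbon homologue under neutral conditions.

Step 31
Reactants: 44 (2E,4E)-dienal
Product: 45 (E,E,E)-trienyl iodide
Conditions: CHI3, CrCl2, THF, 0 °C, dark
Reagents that add atoms: iodoform, IC(I)I
Why: Takai olefination: the geminal dichromium reagent adds to the aldehyde and eliminates to the (E)-iodoalkene, and the free hydroxyl is tolerated.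

Step 32
Reactants: 45 (E,E,E)-trienyl iodide
Product: 46 C16–C25 tetraenylstannane
Conditions: (E)-Bu3SnCH=CHSnBu3 (3 equiv), PdCl2(MeCN)2 (cat.), DMF, rt, dark
Reagents that add atoms: (E)-1,2-bis(tributylstannyl)ethene, CCCC[Sn](CCCC)(CCCC)/C=C/[Sn](CCCC)(CCCC)CCCC
Why: Stille mono-coupling with excess bis-stannane adds C16–C17 with retention of geometry and leaves the second stannyl group.

Step 33
Reactants: 38 bis(triethylsilyl) acid; 46 C16–C25 tetraenylstannane
Product: 48 seco ester, via mixed anhydride 47 (not isolated)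
Conditions: 2,4,6-Cl3C6H2COCl, Et3N, THF, rt; then 46, DMAP, toluene, rt
Reagents that add atoms: none
Why: Yamaguchi esterification: the mixed anhydride is attacked through its acylpyridinium by the only free hydroxyl (O25).

Step 34
Reactants: 48 seco ester
Product: 49 protected macrolide
Conditions: Pd2(dba)3, AsPh3, iPr2NEt, DMF/THF (1 mM), rt, dark
Reagents that add atoms: none
Why: intramolecular Stille coupling of the iodoalkene with the tetraenylstannane closes the 26-membered ring at C15–C16 and completes the all-E pentaene with retention at both alkenes, high dilution holding back oligomers.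

Step 35
Reactants: 49 protected macrolide
Product: 50 tris-acetonide macrolide
Conditions: HF·pyridine, pyridine, THF, 0 °C → rt
Reagents that add atoms: none
Why: buffered fluoride should remove the three silyl ethers (O1', O3, O24) without touching the acetonides, the lactone or the pentaene.

Step 36
Reactants: 50 tris-acetonide macrolide
Product: 51 CNP0296784.1
Conditions: Dowex 50W-X8 (H+ form), MeOH, rt, dark
Reagents that add atoms: none
Why: mild acid-resin methanolysis of the three acetonides should release the remaining six hydroxyls without ionising the allylic C13 and C24 positions.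

**Compound list**

1 | L-arabinose (open-chain form) | O=C[C@H](O)[C@@H](O)[C@@H](O)CO | starting material
2 | L-arabinose diethyl dithioacetal | CCSC(SCC)[C@H](O)[C@@H](O)[C@@H](O)CO | intermediate
3 | 2,3:4,5-di-O-isopropylidene-L-arabinose diethyl dithioacetal | CCSC(SCC)[C@@H]1OC(C)(C)O[C@H]1[C@@H]1COC(C)(C)O1 | intermediate
4 | 2,3:4,5-di-O-isopropylidene-aldehydo-L-arabinose | O=C[C@@H]1OC(C)(C)O[C@H]1[C@@H]1COC(C)(C)O1 | intermediate
5 | 1,2-dideoxy-3,4:5,6-di-O-isopropylidene-L-arabino-hex-1-ynitol | C#C[C@@H]1OC(C)(C)O[C@H]1[C@@H]1COC(C)(C)O1 | intermediate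
6 | (E)-alkenyl(dimethyl)alane from syn addition of Me–Al to 5 (Al on C15, Me on C14) | C[Al](C)/C=C(\C)[C@@H]1OC(C)(C)O[C@H]1[C@@H]1COC(C)(C)O1 | intermediate
7 | (E)-1,2-dideoxy-1-iodo-2-C-methyl-3,4:5,6-di-O-isopropylidene-L-arabino-hex-1-enitol | I/C=C(\C)[C@@H]1OC(C)(C)O[C@H]1[C@@H]1COC(C)(C)O1 | intermediate
8 | (E)-1,2-dideoxy-1-iodo-2-C-methyl-3,4-O-isopropylidene-L-arabino-hex-1-enitol (5,6-diol) | I/C=C(\C)[C@@H]1OC(C)(C)O[C@H]1[C@@H](O)CO | intermediate
9 | 6-O-tosylate of 8 | I/C=C(\C)[C@@H]1OC(C)(C)O[C@H]1[C@@H](O)COS(=O)(=O)c1ccc(C)cc1 | intermediate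
10 | (E)-5,6-anhydro-1,2-dideoxy-1-iodo-2-C-methyl-3,4-O-isopropylidene-L-arabino-hex-1-enitol (C10–C15 epoxide, oxirane CH of S configuration) | I/C=C(\C)[C@@H]1OC(C)(C)O[C@H]1[C@@H]1CO1 | intermediate
11 | (R)-epichlorohydrin | ClC[C@H]1CO1 | starting material
12 | (R)-1-chloropent-4-en-2-ol | ClC[C@H](O)CC=C | intermediate
13 | (R)-2-allyloxirane | C=CC[C@@H]1CO1 | intermediate
14 | 2-(tert-butyldimethylsilyl)-1,3-dithiane | CC(C)(C)[Si](C)(C)C1SCCCS1 | starting material
15 | lithium (R)-1-[2-(tert-butyldimethylsilyl)-1,3-dithian-2-yl]pent-4-en-2-olate | CC(C)(C)[Si](C)(C)C1(C[C@@H](CC=C)O[Li])SCCCS1 | intermediate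
16 | 2-lithio-2-[(R)-2-(tert-butyldimethylsilyloxy)pent-4-enyl]-1,3-dithiane | [Li]C1(C[C@@H](CC=C)O[Si](C)(C)C(C)(C)C)SCCCS1 | intermediate
17 | C5–C15 dithiane alcohol: C9 as 1,3-dithiane, O7 silylated, O11 free, C12/C13 acetonide, (E)-iodoalkene; C7 and C11–C13 arranged as in the target | I/C=C(\C)[C@@H]1OC(C)(C)O[C@H]1[C@@H](O)CC1(SCCCS1)C[C@H](O[Si](C)(C)C(C)(C)C)CC=C | intermediate
18 | C9 ketone with free C11 hydroxyl and O7 silyl ether | I/C=C(\C)[C@@H]1OC(C)(C)O[C@H]1[C@@H](O)CC(=O)C[C@H](O[Si](C)(C)C(C)(C)C)CC=C | intermediate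
19 | anti-C9/C11 diol, O7 silyl ether (C9 as in the target) | I/C=C(\C)[C@@H]1OC(C)(C)O[C@H]1[C@@H](O)C[C@H](O)C[C@H](O[Si](C)(C)C(C)(C)C)CC=C | intermediate
20 | C9/C11 acetonide, O7 silyl ether, terminal alkene at C5 | I/C=C(\C)[C@@H]1OC(C)(C)O[C@H]1[C@@H]1C[C@@H](C[C@H](O[Si](C)(C)C(C)(C)C)CC=C)OC(C)(C)O1 | intermediate
21 | C7 alcohol (homoallylic), bis-acetonide | I/C=C(\C)[C@@H]1OC(C)(C)O[C@H]1[C@@H]1C[C@@H](C[C@H](O)CC=C)OC(C)(C)O1 | intermediate
22 | C7 bromoacetate | I/C=C(\C)[C@@H]1OC(C)(C)O[C@H]1[C@@H]1C[C@@H](C[C@H](OC(=O)CBr)CC=C)OC(C)(C)O1 | intermediate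
23 | vicinal diol from dihydroxylation of the terminal alkene of 22 (both epimers) | I/C=C(\C)[C@@H]1OC(C)(C)O[C@H]1[C@@H]1C[C@@H](C[C@H](OC(=O)CBr)CC(O)CO)OC(C)(C)O1 | intermediate
24 | C5 aldehyde with O7 bromoacetate | I/C=C(\C)[C@@H]1OC(C)(C)O[C@H]1[C@@H]1C[C@@H](C[C@H](OC(=O)CBr)CC=O)OC(C)(C)O1 | intermediate
25 | diiodosamarium enolate of the O7 acetate (C3–C4 enolate), C5 aldehyde | I/C=C(\C)[C@@H]1OC(C)(C)O[C@H]1[C@@H]1C[C@@H](C[C@H](OC(=C)O[Sm](I)I)CC=O)OC(C)(C)O1 | intermediate
26 | (4S,6R)-4-hydroxy-6-substituted tetrahydropyran-2-one (trans; lactone O7–C3, hydroxyl on C5) | I/C=C(\C)[C@@H]1OC(C)(C)O[C@H]1[C@@H]1C[C@@H](C[C@H]2C[C@H](O)CC(=O)O2)OC(C)(C)O1 | intermediate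
27 | N-methoxy-N-methyl amide at C3 with syn C5/C7 diol | I/C=C(\C)[C@@H]1OC(C)(C)O[C@H]1[C@@H]1C[C@@H](C[C@H](O)C[C@H](O)CC(=O)N(C)OC)OC(C)(C)O1 | intermediate
28 | C3 Weinreb amide, C5/C7 acetonide (tris-acetonide) | I/C=C(\C)[C@@H]1OC(C)(C)O[C@H]1[C@@H]1C[C@@H](C[C@H]2C[C@@H](CC(=O)N(C)OC)OC(C)(C)O2)OC(C)(C)O1 | intermediate
29 | C3 aldehyde (C3–C15 fragment, tris-acetonide, (E)-iodoalkene) | I/C=C(\C)[C@@H]1OC(C)(C)O[C@H]1[C@@H]1C[C@@H](C[C@H]2C[C@@H](CC=O)OC(C)(C)O2)OC(C)(C)O1 | intermediate
30 | methyl 3-oxooctanoate | CCCCCC(=O)CC(=O)OC | starting material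
31 | methyl (S)-3-hydroxyoctanoate | CCCCC[C@H](O)CC(=O)OC | intermediate
32 | (S)-3-hydroxyoctanoic acid | CCCCC[C@H](O)CC(=O)O | intermediate
33 | (2S,6S)-2-tert-butyl-6-pentyl-1,3-dioxan-4-one (cis) | CCCCC[C@H]1CC(=O)O[C@@H](C(C)(C)C)O1 | intermediate
34 | lithium enolate of 33 | CCCCC[C@H]1C=C(O[Li])O[C@@H](C(C)(C)C)O1 | intermediate
35 | aldol adduct: dioxanone carrying at its C5 (target C2, trans to pentyl) the C3 carbinol chain; C1', C2, C3 as in the target | I/C=C(\C)[C@@H]1OC(C)(C)O[C@H]1[C@@H]1C[C@@H](C[C@H]2C[C@@H](C[C@@H](O)[C@@H]3C(=O)O[C@@H](C(C)(C)C)O[C@H]3CCCCC)OC(C)(C)O2)OC(C)(C)O1 | intermediate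
36 | C1 acid with free C1' and C3 hydroxyls (C1–C15 fragment) | I/C=C(\C)[C@@H]1OC(C)(C)O[C@H]1[C@@H]1C[C@@H](C[C@H]2C[C@@H](C[C@@H](O)[C@H](C(=O)O)[C@@H](O)CCCCC)OC(C)(C)O2)OC(C)(C)O1 | intermediate
37 | triethylsilyl ester of the O1',O3-bis(triethylsilyl) acid | I/C=C(\C)[C@@H]1OC(C)(C)O[C@H]1[C@@H]1C[C@@H](C[C@H]2C[C@@H](C[C@@H](O[Si](CC)(CC)CC)[C@H](C(=O)O[Si](CC)(CC)CC)[C@@H](O[Si](CC)(CC)CC)CCCCC)OC(C)(C)O2)OC(C)(C)O1 | intermediate
38 | O1',O3-bis(triethylsilyl) C1–C15 acid | I/C=C(\C)[C@@H]1OC(C)(C)O[C@H]1[C@@H]1C[C@@H](C[C@H]2C[C@@H](C[C@@H](O[Si](CC)(CC)CC)[C@H](C(=O)O)[C@@H](O[Si](CC)(CC)CC)CCCCC)OC(C)(C)O2)OC(C)(C)O1 | intermediate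
39 | 3,4-di-O-acetyl-L-fucal | C[C@@H]1OC=C[C@H](OC(C)=O)[C@@H]1OC(C)=O | starting material
40 | L-fucal | C[C@@H]1OC=C[C@H](O)[C@@H]1O | intermediate
41 | 3-O-acetyl-L-fucal | C[C@@H]1OC=C[C@H](OC(C)=O)[C@@H]1O | intermediate
42 | 3-O-acetyl-4-O-(tert-butyldimethylsilyl)-L-fucal | C[C@@H]1OC=C[C@H](OC(C)=O)[C@@H]1O[Si](C)(C)C(C)(C)C | intermediate
43 | (2E,4S,5S)-4-(tert-butyldimethylsilyloxy)-5-hydroxyhex-2-enal | C[C@H](O)[C@@H](O[Si](C)(C)C(C)(C)C)/C=C/C=O | intermediate
44 | (2E,4E,6S,7S)-6-(tert-butyldimethylsilyloxy)-7-hydroxyocta-2,4-dienal | C[C@H](O)[C@@H](O[Si](C)(C)C(C)(C)C)/C=C/C=C/C=O | intermediate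
45 | (2S,3S,4E,6E,8E)-3-(tert-butyldimethylsilyloxy)-9-iodonona-4,6,8-trien-2-ol | C[C@H](O)[C@@H](O[Si](C)(C)C(C)(C)C)/C=C/C=C/C=C/I | intermediate
46 | (2S,3S,4E,6E,8E,10E)-3-(tert-butyldimethylsilyloxy)-11-(tributylstannyl)undeca-4,6,8,10-tetraen-2-ol | C[C@H](O)[C@@H](O[Si](C)(C)C(C)(C)C)/C=C/C=C/C=C/C=C/[Sn](CCCC)(CCCC)CCCC | intermediate
47 | mixed anhydride of 38 with 2,4,6-trichlorobenzoic acid | I/C=C(\C)[C@@H]1OC(C)(C)O[C@H]1[C@@H]1C[C@@H](C[C@H]2C[C@@H](C[C@@H](O[Si](CC)(CC)CC)[C@H](C(=O)OC(=O)c3c(Cl)cc(Cl)cc3Cl)[C@@H](O[Si](CC)(CC)CC)CCCCC)OC(C)(C)O2)OC(C)(C)O1 | intermediate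
48 | seco ester: C1 acid 38 esterified with O25 of 46 (iodoalkene at C15, stannane at C16) | I/C=C(\C)[C@@H]1OC(C)(C)O[C@H]1[C@@H]1C[C@@H](C[C@H]2C[C@@H](C[C@@H](O[Si](CC)(CC)CC)[C@H](C(=O)O[C@@H](C)[C@@H](O[Si](C)(C)C(C)(C)C)/C=C/C=C/C=C/C=C/[Sn](CCCC)(CCCC)CCCC)[C@@H](O[Si](CC)(CC)CC)CCCCC)OC(C)(C)O2)OC(C)(C)O1 | intermediate
49 | protected macrolide: O1',O3-bis(triethylsilyl), O24-tert-butyldimethylsilyl, 5,7-, 9,11- and 12,13-acetonides | CCCCC[C@H](O[Si](CC)(CC)CC)[C@H]1C(=O)O[C@@H](C)[C@@H](O[Si](C)(C)C(C)(C)C)/C=C/C=C/C=C/C=C/C=C(\C)[C@@H]2OC(C)(C)O[C@H]2[C@@H]2C[C@H](OC(C)(C)O2)C[C@H]2C[C@H](OC(C)(C)O2)C[C@H]1O[Si](CC)(CC)CC | intermediate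
50 | macrolide 5,7:9,11:12,13-tris-acetonide with free O1', O3, O24 | CCCCC[C@H](O)[C@H]1C(=O)O[C@@H](C)[C@@H](O)/C=C/C=C/C=C/C=C/C=C(\C)[C@@H]2OC(C)(C)O[C@H]2[C@@H]2C[C@H](OC(C)(C)O2)C[C@H]2C[C@H](OC(C)(C)O2)C[C@H]1O | intermediate
51 | CNP0296784.1 | CCCCC[C@H](O)[C@H]1C(=O)O[C@@H](C)[C@@H](O)/C=C/C=C/C=C/C=C/C=C(\C)[C@H](O)[C@@H](O)[C@@H](O)C[C@H](O)C[C@H](O)C[C@H](O)C[C@H]1O | target

**Totals and risks**

Total step count: 36. Longest linear sequence: 25 steps (steps 1–7, 9–19, 23–25, 33–36).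

Most likely to fail, step 23: erosion of diastereoselectivity by double stereodifferentiation with the chiral, β-branched aldehyde, and slow addition that lets the dioxanone enolate open by β-elimination. The fallback reverses the roles of the two partners and forms C2–C1' instead of C2–C3. It sets out from 29. A Mukaiyama aldol with 1-methoxy-1-(trimethylsilyloxy)ethene (BF3·OEt2, CH2Cl2, −78 °C; open transition state, 1,3-anti induction by the C5 oxygen) should give the methyl 3-hydroxy ester F1. LiOH then gives the 3-hydroxy acid F2, and pivalaldehyde/PPTS gives the cis dioxanone F3. Its lithium enolate is added to the small, achiral hexanal (entry trans to the C4 chain, anti adduct) to give the aldol adduct F4. LiOH opens F4 to 36, where the route is rejoined.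

Step 33: sluggish acylation of the secondary O25 by the doubly β-branched C1 acid, with slow decay of the stannane in the meantime. The fallback turns the esterification into a ring closure. It sets out from 38 and 46. An intermolecular Stille coupling (Pd2(dba)3, AsPh3, DMF) joins C15 and C16 to give the seco hydroxy acid F5. Shiina macrolactonisation (2-methyl-6-nitrobenzoic anhydride, DMAP, toluene, high dilution) then closes the lactone and returns to the route at 49.

Step 16: loss of the bromoacetate by β-elimination from the β-acyloxy aldehyde before cyclisation, or protonation of the samarium enolate (plain debromination). The fallback uses reagent control in place of the tether. It sets out from 20. OsO4/NaIO4 cleavage gives the O7-silyl C5 aldehyde F6. Brown allylation with the antipode of B-allyldiisopinocampheylborane that delivers the target C5 configuration gives the homoallylic alcohol F7. Bu4NF gives the syn diol F8, and Me2C(OMe)2/PPTS gives the acetonide alkene F9. A second OsO4/NaIO4 cleavage returns to the route at 29.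

**Further compounds**

F1 | step 23 | methyl 3-hydroxy ester from 29 (C3 carbinol anti to O5, C1 as methyl ester, C2 unsubstituted) | I/C=C(\C)[C@@H]1OC(C)(C)O[C@H]1[C@@H]1C[C@@H](C[C@H]2C[C@@H](C[C@@H](O)CC(=O)OC)OC(C)(C)O2)OC(C)(C)O1
F2 | step 23 | 3-hydroxy acid from F1 | I/C=C(\C)[C@@H]1OC(C)(C)O[C@H]1[C@@H]1C[C@@H](C[C@H]2C[C@@H](C[C@@H](O)CC(=O)O)OC(C)(C)O2)OC(C)(C)O1
F3 | step 23 | cis-2-tert-butyl-1,3-dioxan-4-one of F2 (ring through O3, C3, C2, C1) | I/C=C(\C)[C@@H]1OC(C)(C)O[C@H]1[C@@H]1C[C@@H](C[C@H]2C[C@@H](C[C@@H]3CC(=O)O[C@H](C(C)(C)C)O3)OC(C)(C)O2)OC(C)(C)O1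
F4 | step 23 | aldol adduct of F3 with hexanal (C1' carbinol on C2, trans to the C4 chain) | I/C=C(\C)[C@@H]1OC(C)(C)O[C@H]1[C@@H]1C[C@@H](C[C@H]2C[C@@H](C[C@@H]3[C@@H]([C@@H](O)CCCCC)C(=O)O[C@H](C(C)(C)C)O3)OC(C)(C)O2)OC(C)(C)O1
F5 | step 33 | seco hydroxy acid with complete all-E pentaene (free C1 acid, free O25) | C[C@H](O)[C@@H](O[Si](C)(C)C(C)(C)C)/C=C/C=C/C=C/C=C/C=C(\C)[C@@H]1OC(C)(C)O[C@H]1[C@@H]1C[C@@H](C[C@H]2C[C@@H](C[C@@H](O[Si](CC)(CC)CC)[C@H](C(=O)O)[C@@H](O[Si](CC)(CC)CC)CCCCC)OC(C)(C)O2)OC(C)(C)O1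
F6 | step 16 | C5 aldehyde with O7 silyl ether | I/C=C(\C)[C@@H]1OC(C)(C)O[C@H]1[C@@H]1C[C@@H](C[C@H](O[Si](C)(C)C(C)(C)C)CC=O)OC(C)(C)O1
F7 | step 16 | C5 homoallylic alcohol (syn to O7), O7 silyl ether | I/C=C(\C)[C@@H]1OC(C)(C)O[C@H]1[C@@H]1C[C@@H](C[C@H](O[Si](C)(C)C(C)(C)C)C[C@H](O)CC=C)OC(C)(C)O1
F8 | step 16 | syn C5/C7 diol with terminal alkene | I/C=C(\C)[C@@H]1OC(C)(C)O[C@H]1[C@@H]1C[C@@H](C[C@H](O)C[C@H](O)CC=C)OC(C)(C)O1
F9 | step 16 | C5/C7 acetonide with terminal alkene at C3 | I/C=C(\C)[C@@H]1OC(C)(C)O[C@H]1[C@@H]1C[C@@H](C[C@H]2C[C@@H](CC=C)OC(C)(C)O2)OC(C)(C)O1
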